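In a closed flask the E charged stays on the books, and if each E binds one X, then at 1.50 equiv of X at least 33.3 % of the X charge outlasts E, even if E is used up completely.

| flask | E | X | temperature | remark | time |
|---|---|---|---|---|---|
| red | 0.12 M | 1.5 equiv | 25 °C | the very flask that is asked about, followed so far |  |
| violet | 0.060 M | 1.5 equiv | 20 °C | run made earlier |  |
| flask | 0.12 M | 1.50 equiv | 25 °C |  | 5.0 d |

- red (time / h: G / %): 10.0: 25; 20.0: 39; 30.0: 46; 40.0: 46; 48.0: 48; 60.0: 52; 72.0: 52
- violet (time / h: G / %): 0.250: 2; 0.667: 0; 1.33: 0; 2.00: 0; 3.00: 6; 4.00: 7; 5.00: 12

(scatter of a reading: 1.5 percentage points)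

- as a solid, counted per litre of solution: E
- G that was removed still counts
- at the start none of E is in solution
- additions bring no volume worth counting

- winter: at 5.0 d raise the temperature by 25 K, then wait 10 d
- dusk: at 5.0 d add X, 100 % of the amount charged, then wait 10 d
- summer: at 5.0 d take out 90 % of the G then present, then wait 10 d
- midnight: change nothing and wait 10 d more

- G, in percent of the E first charged, at 5.0 d
- which option adds most G ("none" when 2 percentage points or less is all one gets) (winter / dusk / summer / midnight / none)
- G present, with what was taken out counted in, in percent of the E first charged, after dusk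
- G present, with what was taken out counted in, in percent of the E first charged, after midnight

Red is the asked flask followed so far, and I want to bracket its G after dusk, the option that adds 100 % of the X charged. The charge bounds G from above at 100 %. I take the last red reading, 52 %, with its scatter, as the bottom, as the red readings at 60.0 h and 72.0 h are equal.

To tighten the top, I take the rate as a constant times X times its partner, both as fractions of their charges. Red made G at 0.0250 h⁻¹ over its first 10.0 h, and neither fraction can exceed one, so the constant is at least that large. The readings at 60.0 h and 72.0 h are equal, so the late slope is zero, give or take 0.00177 h⁻¹ from the scatter. Dividing that slope by the early rate and the floor gives 21.2 %. This is the reachable pool, my estimate, under this rate law, of the share of the charge that could still react with X while the slope stays within the scatter. A second dose brings X but no partner, so E, not X, looks like the limiting reagent. My bracket for dusk runs from 52 % to 73.2 %, provided nothing else destroys X or takes up G.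

The forecast gives 52 % now, 52 % after midnight, 92 % after dusk and dusk as best, saying “Both readings favour more X”. Its dusk figure stands above my bracket.

The flask gives 53.0 % now and 53.3 % after dusk, inside the bracket, a gain of 0.34 percentage points. The best option is winter, with 24 points, and summer adds 18 points.

    E ⇌ L, rate k1*(cs1 - [L]) while solid is left; crystals form when [L] > cs1 (solubility = 0.0640 M, k = 0.0102 min⁻¹)
    E → Z (k = 9.38 × 10⁻⁷ min⁻¹, Ea = 108 kJ mol⁻¹)
    G ⇌ J (K = 0.604, k = 8.03 × 10⁻⁴ min⁻¹, Ea = 90.0 kJ mol⁻¹, ΔH = −56.0 kJ mol⁻¹)
    E + G → Q (k = 0.0260 M⁻¹ min⁻¹, Ea = 79.0 kJ mol⁻¹)
    L + X → G (k = 0.00828 M⁻¹ min⁻¹, Ea = 77.0 kJ mol⁻¹)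
    (constants at 25 °C)

At 120 h the flask holds X at 39 % of its charge, above the floor of 33.3 %, and E at 0 % with L at 0.708 %, below the reachable pool of 21.2 %. G at 53.0 % and J at 31.8 % relax by their own step alone with a half-life of 5.42 h, short against the 5.0 d. At the same equivalents and time, the neighbour flask with 0.30 M of E holds X at 51 %, again above the floor, and L at 0 %, below the pool read on red.

The earlier runs and the new flask stem from a simulated flask from invented constants; noise was put on by code.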